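## Analysis of the target

Target 26 is a tetracycle. A 5,6-dimethyl-2-pyranone (ring A) is joined through a methylene (C11) and a ketal oxygen into a dihydropyran (ring B). Ring B is fused along C1–C7 to a seven-membered carbocycle (ring C, C1 ketal carbon, C2 CHOH, C3 ketone, C4 tertiary carbinol, C5 alkene carbon, C6 CHMe, C7 CH). Ring C is fused along C4–C5 to a gem-dimethylcyclopentenone (ring D, adding C8 =CH, C9 C=O, C10 CMe2).

There are five stereocentres: C1 (S), C2 (R), C4 (R), C6 (R) and C7 (R). Rings B and C are trans-fused; the C1 and C4 hydroxyls and C11 lie on one face of ring C, and the C2 hydroxyl, the C6 methyl and the ring B oxygen on the other.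

The sensitive groups are the hemiketal, the two α-ketol units that flank the C3 ketone (acyloin shifts under base), the enone and the base-labile pyranone. Ring–chain tautomerism of the hemiketal exposes a 2-hydroxy-1,3-diketone, so C1 (and in principle C2) are configurationally mobile, whereas C4 and C6 are not.

The difficulty is the run of four oxidised carbons C1–C4 on a seven-membered ring, with quaternary C4 wedged between a ketone and CMe2. The strategy rests on two observations. C6–C7 is the only ring C bond between two carbons that carry no oxygen. The oxygens on C1, C2 and C4 (with the C9 carbonyl) are what remains when the enol-type alkenes C1=C2 and C4=C5–C8=C9 are oxidised, and these are exactly the alkenes that a divinylcyclopropane rearrangement forming C6–C7 leaves behind.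

## Retrosynthetic reasoning

**26 from 25.** The three hydroxyls are unmasked last from tris(silyl) compound 25. Nothing is cut, but the hemiketal carbon C1 is allowed to find its preferred configuration by ring opening and reclosure once the silyl ketal is gone.

**25 from 23 via 24.** The C3 ketone is kept at the alcohol oxidation level, as an oxidatively removable benzyl-type ether, until C1 is locked as a ketal. C2–H then never sits between two free carbonyls while protecting groups are still in place.

**23 from 19 and 22.** Ring B is cut at C7–C11 and C1–O. These are the two bonds a hetero-Diels–Alder reaction of pyranone methide 22 (released from Mannich base 21, made from pyranone 20) forms with the C1=C7 enol silane 19. This attaches ring A without any organometallic chemistry on the pyranone and sets C7 anti to the C6 methyl.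

**19 from 15 via 18 and 17.** The C1=C7 enol silane needs a C1 ketone whose other α-carbon is blocked; the C2 silyloxy group in 18 does this. The C2 oxygen in diol 15 sits on the wrong face, so it is inverted (15 to 17) before protection.

**15 from 13.** The C2 and C4 hydroxyls, the C1 ketone and the C9 enone are all removed in one retrosynthetic step, back to the two enol silanes of 13. The forward oxidation must attack both alkenes from the face not covered by the folded ring, which sets C4.

**13 from 12 (key disconnection).** The C6–C7 bond is cut and the C2–C4 bond is re-formed, giving spiro divinylcyclopropane 12. This is the only place where ring C can be opened without touching an oxygenated carbon. It exchanges a seven-membered ring with a remote stereocentre for a cyclopropane whose configuration, together with the alkene geometry, dictates C6.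

**12 from 9 via 11 and 10.** Both enol silanes come from diketone 11 in one enolisation. Its 3-ethylcyclopentenone is traced to cyclopropyl enone 9 by an alkylative 1,3-carbonyl transposition (through 10). That puts the ring D oxygen on C5 in the early intermediates, where it is needed for the next two disconnections.

**9 from 6 via 8 and 7.** The cyclopropane is cut at C2–C3 and C2–C4, back to allylic diazoacetate 6. The ester tether (lactone 7) forces the C1 carbon on C2 to be cis to C5, and the retained enol ether geometry places the C3 ether trans to it. Opening 7 with a methyl nucleophile and oxidising 8 gives 9.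

**6 from 1 via 4 and 3.** The enol ether carbon C3 is removed as a formyl group from the only enolisable position of enone 1. The C5 carbonyl of 3 serves twice: it fixes the enol ether geometry (ether oxygen away from the carbonyl), and after enantioselective reduction to 4 it carries the stereocentre from which the whole absolute configuration is relayed.

## Alternatives that were turned down

**Alternative 1:** Ring C is cut at C1–C2 and C3–C4, with the C4 oxygen as a bridge to C1. In the forward direction a dirhodium carboxylate converts an acyclic diazo ketone into a carbenoid at C4, the C1 ester carbonyl captures it, and the six-membered carbonyl ylide adds to vinylene carbonate A1 to give the oxygen-bridged ketal A2.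
- In its favour: one step closes ring C and oxygenates C1, C2, C3 and C4; C6 and C7 can be set beforehand in an open chain; the route is convergent.
- Against it: ester carbonyls are reluctant ylide partners, and a carbenoid flanked by a ketone and a quaternary carbon has 1,2-shift and Wolff pathways open. Nothing enforces the face of dipolarophile approach relative to C6 and C7. The carbonate delivers a cis C2/C3 diol that must then be differentiated next to a ketal. Ring D still has to be closed by aldol condensation onto a hindered ketone with a β-oxygen at C4, and the C11 ester must later be joined to the pyranone through a separate C–C bond formation.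
- Comparison: it is stronger on convergence and on delivering the C1–C4 oxidation pattern directly. The chosen strategy offers instead a strain-driven, stereospecific ring closure whose only new stereocentre follows from alkene geometry, a ring D present from the first step, and attachment of ring A by a cycloaddition.

**Alternative 2:** Ring C is cut at C5–C6 and C1–C7. The oxidopyrylium betaine A3 and the N-crotonyl oxazolidinone A4 (enantiomer chosen for the drawn configuration of the adduct) combine in a (5+2) cycloaddition to the 8-oxabicyclo[3.2.1]octenone A5.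
- In its favour: this cycloaddition class is robust, makes two C–C bonds, sets C6 and C7 together from the alkene geometry, and takes its absolute configuration from an auxiliary. On C7 and on precedent for absolute control it is stronger than the chosen route.
- Against it: the oxidation levels are wrong. C1 arrives as a CH–O and must be raised to the ketal level, C5 carries a bridge oxygen that must be removed reductively, and C2 is an unoxygenated alkene carbon. Ring D needs an aldol of an isopropyl ketone onto C4 that creates two adjacent quaternary carbons, followed by dehydrogenation. The C7 acyl group must be reduced and coupled to a pyranone. A β-substituted acrylimide is also a sluggish partner for a 2-substituted betaine.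
- Comparison: the chosen strategy sets C7 later and less directly, but needs no redox correction at C1 and C5 and gives the C5=C8 enone and both ring D oxygens from one oxidation.

**Alternative 3:** Ring C is cut at C3–C4. A carbene from the triazolium salt A6 and an amine base turns a C3 aldehyde into an acyl anion equivalent that adds to one ketone of a 2,2-dimethylcyclopentane-1,3-dione unit, giving α-ketol A7.
- In its favour: the C3 ketone and C4 tertiary carbinol are made together, redox-neutrally, exactly as in the target. On that point it is stronger than the chosen route, which needs ether cleavage and oxidation at C3 and a separate oxidation for C4.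
- Against it: acyl-anion closure of a seven-membered ring is less favourable than the usual five- and six-membered cases. Which dione carbonyl is attacked, and from which face, must be controlled by C5 and C6 with an achiral carbene. The α-silyloxy aldehyde can epimerise at C2 under the basic conditions and the product can revert by retro-benzoin. The C5=C8 alkene must afterwards be introduced next to the tertiary carbinol, and the open-chain precursor needs its own stereocontrolled synthesis.
- Comparison: the chosen strategy gives up the direct C3/C4 construction and gains an irreversible, stereospecific ring closure and an enone that arises without a dehydrogenation step.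

Key step: step 10

## Route

Remark on numbering: the target locants C1–C11 defined in the analysis are used for all intermediates, and CIP descriptors quoted with them refer to these locants.

Assumption: the hemiketal carbon C1 of 26 has the thermodynamically preferred configuration (trans-fused ring B, axial hydroxyl), because ring–chain tautomerism makes this centre mobile; it is therefore set by equilibration in the last step.

Step 1
Reactants: 1 4,4-dimethylcyclopent-2-en-1-one
Product: 3 (5E)-5-{[(4-methoxybenzyl)oxy]methylidene}-4,4-dimethylcyclopent-2-en-1-one, via sodium hydroxymethylidene enolate 2 (not isolated)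
Conditions: NaH, HCO2Et, THF, 0 °C → rt; then 4-MeOC6H4CH2Cl, Bu4NI (cat.), DMF, rt
Reagents that add atoms: ethyl formate (CCOC=O); 4-methoxybenzyl chloride (COc1ccc(CCl)cc1)
Why: Crossed Claisen formylation can only occur at the α′-methylene (the future C4), since the γ-carbon is quaternary; O-alkylation of the resulting enolate is favoured because C-alkylation would build two adjacent quaternary carbons. The E isomer, with the ether oxygen turned away from the carbonyl and towards CMe2, is the dipole-minimised form usual for 2-(alkoxymethylidene) ketones; this geometry later places the C3 ether trans to both vinyl groups of the cyclopropane.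

Step 2
Reactants: 3 (5E)-5-{[(4-methoxybenzyl)oxy]methylidene}-4,4-dimethylcyclopent-2-en-1-one
Product: 4 (1S,5E)-5-{[(4-methoxybenzyl)oxy]methylidene}-4,4-dimethylcyclopent-2-en-1-ol
Conditions: (R)-2-methyl-CBS-oxazaborolidine (20 mol%), BH3·SMe2, THF, −40 °C; MeOH, then aq. NaHCO3
Reagents that add atoms: none
Why: Corey–Bakshi–Shibata 1,2-reduction; the fully substituted alkylidene carbon should act as the large group and the CH=CH arm as the small one, so the (R)-catalyst should give the (S)-carbinol (C5 in target numbering). The work-up is kept basic because this doubly allylic carbinol ionises easily.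

Step 3
Reactants: 4 (1S,5E)-5-{[(4-methoxybenzyl)oxy]methylidene}-4,4-dimethylcyclopent-2-en-1-ol
Product: 6 (1S,5E)-5-{[(4-methoxybenzyl)oxy]methylidene}-4,4-dimethylcyclopent-2-en-1-yl diazoacetate, via bromoacetate 5 (not isolated)
Conditions: BrCH2COBr, NaHCO3, MeCN, 0 °C; then TsNHNHTs, DBU, THF, 0 °C
Reagents that add atoms: bromoacetyl bromide (BrCC(Br)=O); N,N'-ditosylhydrazine (Cc1ccc(cc1)S(=O)(=O)NNS(=O)(=O)c1ccc(C)cc1)
Why: Acylation followed by the bromoacetate-to-diazoacetate conversion (N-alkylation of the bis-sulfonyl hydrazide and two base-induced sulfinate eliminations) runs under mildly basic conditions that the acid-labile enol ether and allylic ester tolerate; the carbinol stereocentre is not touched.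

Step 4
Reactants: 6 (1S,5E)-5-{[(4-methoxybenzyl)oxy]methylidene}-4,4-dimethylcyclopent-2-en-1-yl diazoacetate
Product: 7 cyclopropane-fused γ-lactone (2R,3S,4R,5S): lactone carbonyl C1 on C2 and ring oxygen on C5; C3 bears the 4-methoxybenzyl ether trans to C1; spiro carbon C4 shared with the 10,10-dimethylcyclopent-8-ene ring
Conditions: Rh2(OAc)4 (1 mol%), CH2Cl2, rt, slow addition of 6
Reagents that add atoms: none
Why: Intramolecular cyclopropanation of an allylic diazoacetate by a rhodium carbenoid; the electrophilic carbenoid should prefer the electron-rich exocyclic enol ether to the ring alkene. The five-membered lactone tether forces C1 on C2 to be cis to C5 and delivers C2 to the face of C4 syn to the carbinol oxygen, and the alkene geometry is retained, so C2, C3 and C4 are set in one step from the C5 stereocentre.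

Step 5
Reactants: 7 cyclopropane-fused γ-lactone
Product: 8 (2R,3S,4S,5S)-C2-acetyl C5-carbinol (1-acetyl-4-hydroxy-2-[(4-methoxybenzyl)oxy]-7,7-dimethylspiro[2.4]hept-5-ene; in equilibrium with its bicyclic lactol)
Conditions: MeLi, THF, −78 °C; AcOH, −78 °C
Reagents that add atoms: methyllithium ([Li]C)
Why: Addition of one equivalent of methyllithium to the lactone; the lithium lactolate does not collapse at low temperature, so over-addition is avoided and the methyl ketone (C1 with C7) is released on quenching.

Step 6
Reactants: 8 C2-acetyl C5-carbinol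
Product: 9 (2R,3S,4R)-1-acetyl-2-[(4-methoxybenzyl)oxy]-7,7-dimethylspiro[2.4]hept-5-en-4-one (C5 ketone conjugated with C8=C9)
Conditions: Dess–Martin periodinane, NaHCO3, CH2Cl2, 0 °C → rt
Reagents that add atoms: none
Why: Dess–Martin oxidation of the open-chain secondary allylic carbinol under buffered conditions that spare the alkoxycyclopropane; the lactol is a ketone hemiketal and cannot be oxidised itself. The C5 stereocentre has done its work and is removed.

Step 7
Reactants: 9 cyclopropyl enone
Product: 10 (2R,3S,4R,5S)-1-acetyl-4-ethyl-4-hydroxy-2-[(4-methoxybenzyl)oxy]-7,7-dimethylspiro[2.4]hept-5-ene (C5 tertiary carbinol; its configuration is of no consequence)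
Conditions: LiN(iPr)2 (1.1 equiv), THF, −78 °C; then EtMgBr–CeCl3, −78 °C; aq. NH4Cl
Reagents that add atoms: ethylmagnesium bromide (CC[Mg]Br)
Why: The acetyl group, the only enolisable site, is parked as its lithium enolate; the non-basic organocerium reagent then adds 1,2 to the hindered enone carbonyl, probably from the face away from the C1 side chain.

Step 8
Reactants: 10 tertiary allylic carbinol
Product: 11 (2R,3S,4R)-1-acetyl-4-ethyl-2-[(4-methoxybenzyl)oxy]-7,7-dimethylspiro[2.4]hept-4-en-6-one (C5 ethyl, C5=C8, C9 ketone)
Conditions: pyridinium chlorochromate [C5H5NH][CrO3Cl], NaOAc, 4 Å MS, CH2Cl2, rt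
Reagents that add atoms: pyridinium chlorochromate ([O-][Cr](=O)(=O)Cl.c1cc[nH+]cc1)
Why: Babler–Dauben oxidative transposition: the chromate ester of the tertiary allylic alcohol undergoes a [3,3] shift to C9 and the resulting secondary chromate is oxidised to the enone. This moves the ring D oxygen to C9 next to CMe2 and leaves the ethyl group on C5; the acetate buffer limits ionisation at C5.

Step 9
Reactants: 11 spiro diketone
Product: 12 (2R,3S,4R)-bis(enol silane): cyclopropane C2 bears CH2=C(OSiEt3)–, C3 bears the 4-methoxybenzyl ether, spiro C4 belongs to a ring with (E)-ethylidene on C5, C8=C9(OSiEt3) and 10,10-dimethyl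
Conditions: LiN(iPr)2 (2.5 equiv), Et3SiCl, THF–DMPU, −78 °C; cold NaHCO3 work-up
Reagents that add atoms: chlorotriethylsilane (CC[Si](Cl)(CC)CC)
Why: Kinetic deprotonation occurs at the acetyl methyl group and, because the enone has no α′-hydrogens, at the γ-methylene of the ethyl group; both enolates are silylated on oxygen. The exocyclic dienolate should form with its methyl group syn to C8–H and away from the spiro carbon (allylic 1,3-strain), which is the E geometry.

Step 10
Reactants: 12 spiro bis(enol silane)
Product: 13 (3S,6R)-3-[(4-methoxybenzyl)oxy]-6,10,10-trimethyl-1,9-bis(triethylsilyloxy) bicyclic triene (ring C with C1=C2 and C4=C5; ring D with C8=C9)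
Conditions: toluene (trace Et3N), 90 °C, base-washed glassware
Reagents that add atoms: none
Why: The reaction is a concerted [3,3]-sigmatropic shift through a boat transition state in which C6 bonds to C7 while the cyclopropane bond C2–C4 breaks and the π bonds move to C1=C2 and C4=C5. The closest known reaction type is the thermal rearrangement of cis-divinylcyclopropanes to cyclohepta-1,4-dienes, including substrates whose vinyl group is a silyl enol ether. Ring C is closed by ring expansion of the three-membered ring, a sigmatropic closure with no ionic or radical intermediate, driven by release of cyclopropane strain. The new stereocentre C6 is set stereospecifically: with the (E)-ethylidene methyl on the outside of the boat and the cyclopropane configuration fixed at C2 and C4, C6 becomes R and cis to the C3 ether, whose own configuration is carried through unchanged. The step needs the two vinyl groups cis (secured by the lactone tether of step 4), a hydrogen rather than the ether as the C3 substituent on their face (secured by the E enol ether of 3), and the E-ethylidene (step 9). The spiro ring holds the exocyclic alkene with its π lobe already directed at C7, so no unfavourable conformer has to be populated. No C–H bond is placed for a competing homodienyl hydrogen shift, and the quaternary C10 blocks 1,5-hydrogen shifts in the cyclopentadiene that is formed.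

Step 11
Reactants: 13 bicyclic bis(enol silane)
Product: 15 (2S,3S,4R,6R)-2,4-dihydroxy-3-[(4-methoxybenzyl)oxy]-6,10,10-trimethyl bicyclic 1,9-dione with C5=C8, via bis-epoxide 14 (not isolated)
Conditions: dimethyldioxirane (acetone), CH2Cl2, −78 → −40 °C; then Et3N·3HF, THF, 0 °C
Reagents that add atoms: dimethyldioxirane (CC1(C)OO1)
Why: Rubottom oxidation of the C1=C2 enol silane and vinylogous Rubottom oxidation (γ-hydroxylation) of the silyl dienol ether; fluoride collapses both silyloxy epoxides to the C1 ketone with C2–OH and to the C9 enone with C4–OH. Each alkene should be attacked on the face not covered by the folded seven-membered ring, which is anti to the C3 ether and the C6 methyl; this sets C4 (R) and gives C2 as the epimer that is corrected next.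

Step 12
Reactants: 15 (2S)-diol
Product: 17 (2R,3S,4R,6R)-2,4-dihydroxy-3-[(4-methoxybenzyl)oxy]-6,10,10-trimethyl bicyclic 1,9-dione with C5=C8, via C2 4-nitrobenzoate 16 (not isolated)
Conditions: 4-O2NC6H4CO2H, PPh3, DIAD, toluene, 0 °C → rt; then K2CO3 (cat.), MeOH, 0 °C
Reagents that add atoms: 4-nitrobenzoic acid (O=C(O)c1ccc(cc1)[N+](=O)[O-])
Why: Mitsunobu inversion of the secondary, carbonyl-activated C2 carbinol (the tertiary C4 hydroxyl cannot react), followed by mild methanolysis of the activated ester; C2 now has the R configuration of the target.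

Step 13
Reactants: 17 (2R)-diol
Product: 18 (2R,3S,4R,6R)-2,4-bis(triethylsilyloxy)-3-[(4-methoxybenzyl)oxy]-6,10,10-trimethyl bicyclic 1,9-dione with C5=C8
Conditions: Et3SiOTf, 2,6-lutidine, CH2Cl2, −78 → 0 °C
Reagents that add atoms: triethylsilyl trifluoromethanesulfonate (CC[Si](CC)(CC)OS(=O)(=O)C(F)(F)F)
Why: Silyl triflate silylation of the secondary and the tertiary hydroxyl; this suppresses α-ketol shifts and allows the strong-base enolisation that follows.

Step 14
Reactants: 18 bis(triethylsilyl) ether
Product: 19 (2R,3S,4R,6R)-C1(OSiEt3)=C7 enol silane of 18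
Conditions: LiN(iPr)2 (1.05 equiv), Et3SiCl, THF, −78 °C (in situ quench)
Reagents that add atoms: chlorotriethylsilane (CC[Si](Cl)(CC)CC)
Why: Kinetic enolisation of an α-silyloxy ketone takes place at the unsubstituted α-methylene (C7), away from the oxygenated carbon; the hindered γ-proton of the ring D enone at C6 is kinetically less accessible, and the in situ quench prevents equilibration.

Step 15
Reactants: 20 4-hydroxy-5,6-dimethyl-2H-pyran-2-one
Product: 21 3-[(dimethylamino)methyl]-4-hydroxy-5,6-dimethyl-2H-pyran-2-one
Conditions: CH2O (37% aq.), Me2NH (40% aq.), EtOH, 0 °C → rt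
Reagents that add atoms: formaldehyde (C=O); dimethylamine (CNC)
Why: Mannich reaction at the nucleophilic C3 of the 4-hydroxypyranone gives a storable precursor of the methide.

Step 16
Reactants: 19 C1=C7 enol silane; 21 3-[(dimethylamino)methyl]-4-hydroxy-5,6-dimethyl-2H-pyran-2-one
Product: 23 (1S,2R,3S,4R,6R,7R)-cis-fused silyl ketal: ring B closed between C7–C11 and C1–O; C1 bears OSiEt3; C2 and C4 bear OSiEt3; C3 bears the 4-methoxybenzyl ether, via pyranone methide 22 (not isolated)
Conditions: toluene, 100 °C, N2 sweep
Reagents that add atoms: none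
Why: Thermal loss of dimethylamine gives the pyranone methide, which reacts as an electron-poor 1-oxadiene in an inverse-electron-demand hetero-Diels–Alder reaction with the enol silane; the methylene terminus bonds to C7 and the C4 carbonyl oxygen of the pyranone to C1. Approach anti to the C6 methyl and the C2 silyloxy group sets C7 (R), and suprafacial addition gives the cis-fused ketal.

Step 17
Reactants: 23 cis-fused silyl ketal
Product: 24 (1S,2R,3S,4R,6R,7R)-C3 alcohol of 23
Conditions: DDQ, CH2Cl2–pH 7 buffer, 0 °C
Reagents that add atoms: none
Why: Oxidative cleavage of the 4-methoxybenzyl ether by DDQ under buffered conditions leaves the silyl ethers, the silyl ketal, the enone and the pyranone untouched.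

Step 18
Reactants: 24 C3 alcohol
Product: 25 (1S,2R,4R,6R,7R)-C3 ketone: tris(triethylsilyl) derivative of the C1 epimer of the target
Conditions: Dess–Martin periodinane, NaHCO3, CH2Cl2, rt
Reagents that add atoms: none
Why: Dess–Martin oxidation of the hindered secondary carbinol; because C1 is a ketal at this point, C2–H is flanked by only one carbonyl and should keep its configuration.

Step 19
Reactants: 25 tris(triethylsilyl) C3 ketone
Product: 26 CNP0525404.1 (1S,2R,4R,6R,7R)
Conditions: HF·pyridine, pyridine, THF, 0 °C → rt; then pH 7 phosphate buffer–THF, rt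
Reagents that add atoms: none
Why: Fluoride removes the three silyl groups; the cis-fused hemiketal formed first should equilibrate by ring–chain tautomerism to the trans-fused hemiketal with an axial, anomerically stabilised C1 hydroxyl, which sets C1. The descriptor at C1 stays S although the centre is inverted, because the substituent priorities change when silicon is lost.

## Compound list

1 | 4,4-dimethylcyclopent-2-en-1-one | O=C1C=CC(C)(C)C1 | starting material
2 | sodium enolate of 5-(hydroxymethylidene)-4,4-dimethylcyclopent-2-en-1-one | [Na+].[O-]C=C1C(=O)C=CC1(C)C | intermediate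
3 | (5E)-5-{[(4-methoxybenzyl)oxy]methylidene}-4,4-dimethylcyclopent-2-en-1-one | O=C1C=CC(C)(C)/C1=C\OCc1ccc(OC)cc1 | intermediate
4 | (1S,5E)-5-{[(4-methoxybenzyl)oxy]methylidene}-4,4-dimethylcyclopent-2-en-1-ol | O[C@H]1C=CC(C)(C)/C1=C\OCc1ccc(OC)cc1 | intermediate
5 | (1S,5E)-5-{[(4-methoxybenzyl)oxy]methylidene}-4,4-dimethylcyclopent-2-en-1-yl bromoacetate | BrCC(=O)O[C@H]1C=CC(C)(C)/C1=C\OCc1ccc(OC)cc1 | intermediate
6 | (1S,5E)-5-{[(4-methoxybenzyl)oxy]methylidene}-4,4-dimethylcyclopent-2-en-1-yl diazoacetate | [N-]=[N+]=CC(=O)O[C@H]1C=CC(C)(C)/C1=C\OCc1ccc(OC)cc1 | intermediate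
7 | cyclopropane-fused γ-lactone (2R,3S,4R,5S) | O=C1[C@H]2[C@H](OCc3ccc(OC)cc3)[C@@]24[C@@H](O1)C=CC4(C)C | intermediate
8 | (2R,3S,4S,5S)-1-acetyl-4-hydroxy-2-[(4-methoxybenzyl)oxy]-7,7-dimethylspiro[2.4]hept-5-ene | CC(=O)[C@H]1[C@H](OCc2ccc(OC)cc2)[C@@]13[C@@H](O)C=CC3(C)C | intermediate
9 | (2R,3S,4R)-1-acetyl-2-[(4-methoxybenzyl)oxy]-7,7-dimethylspiro[2.4]hept-5-en-4-one | CC(=O)[C@H]1[C@H](OCc2ccc(OC)cc2)[C@@]13C(=O)C=CC3(C)C | intermediate
10 | (2R,3S,4R,5S)-1-acetyl-4-ethyl-4-hydroxy-2-[(4-methoxybenzyl)oxy]-7,7-dimethylspiro[2.4]hept-5-ene | CC(=O)[C@H]1[C@H](OCc2ccc(OC)cc2)[C@@]13[C@](O)(CC)C=CC3(C)C | intermediate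
11 | (2R,3S,4R)-1-acetyl-4-ethyl-2-[(4-methoxybenzyl)oxy]-7,7-dimethylspiro[2.4]hept-4-en-6-one | CC(=O)[C@H]1[C@H](OCc2ccc(OC)cc2)[C@@]13C(CC)=CC(=O)C3(C)C | intermediate
12 | (2R,3S,4R)-spiro bis(enol silane) with (E)-ethylidene on C5 and 4-methoxybenzyl ether on C3 | C=C(O[Si](CC)(CC)CC)[C@H]1[C@H](OCc2ccc(OC)cc2)[C@@]13/C(=C/C)C=C(O[Si](CC)(CC)CC)C3(C)C | intermediate
13 | (3S,6R)-bicyclic C1 enol silane and C9 silyl dienol ether | CC[Si](CC)(CC)OC1=C[C@H](OCc3ccc(OC)cc3)C2=C(C=C(O[Si](CC)(CC)CC)C2(C)C)[C@H](C)C1 | intermediate
14 | bis-epoxide of 13 (both epoxide oxygens on the face anti to the C3 ether) | CC[Si](CC)(CC)O[C@]12O[C@H]1[C@H](OCc5ccc(OC)cc5)[C@@]34O[C@@]3(C=C(O[Si](CC)(CC)CC)C4(C)C)[C@H](C)C2 | intermediate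
15 | (2S,3S,4R,6R)-2,4-dihydroxy bicyclic 1,9-dione | O=C1[C@@H](O)[C@H](OCc3ccc(OC)cc3)[C@@]2(O)C(=CC(=O)C2(C)C)[C@H](C)C1 | intermediate
16 | C2 4-nitrobenzoate (2R) | O=C1[C@H](OC(=O)c4ccc([N+](=O)[O-])cc4)[C@H](OCc3ccc(OC)cc3)[C@@]2(O)C(=CC(=O)C2(C)C)[C@H](C)C1 | intermediate
17 | (2R,3S,4R,6R)-2,4-dihydroxy bicyclic 1,9-dione | O=C1[C@H](O)[C@H](OCc3ccc(OC)cc3)[C@@]2(O)C(=CC(=O)C2(C)C)[C@H](C)C1 | intermediate
18 | (2R,3S,4R,6R)-2,4-bis(triethylsilyl) ether | O=C1[C@H](O[Si](CC)(CC)CC)[C@H](OCc3ccc(OC)cc3)[C@@]2(O[Si](CC)(CC)CC)C(=CC(=O)C2(C)C)[C@H](C)C1 | intermediate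
19 | (2R,3S,4R,6R)-C1=C7 triethylsilyl enol ether | CC[Si](CC)(CC)OC1=C[C@@H](C)C2=CC(=O)C(C)(C)[C@@]2(O[Si](CC)(CC)CC)[C@@H](OCc3ccc(OC)cc3)[C@H]1O[Si](CC)(CC)CC | intermediate
20 | 4-hydroxy-5,6-dimethyl-2H-pyran-2-one | Cc1oc(=O)cc(O)c1C | starting material
21 | 3-[(dimethylamino)methyl]-4-hydroxy-5,6-dimethyl-2H-pyran-2-one | Cc1oc(=O)c(CN(C)C)c(O)c1C | intermediate
22 | 5,6-dimethyl-3-methylidene-2H-pyran-2,4(3H)-dione | CC1=C(C)C(=O)C(=C)C(=O)O1 | intermediate
23 | (1S,2R,3S,4R,6R,7R)-cis-fused tetracyclic silyl ketal | Cc1oc(=O)c2c(c1C)O[C@@]1(O[Si](CC)(CC)CC)[C@H](O[Si](CC)(CC)CC)[C@H](OCc4ccc(OC)cc4)[C@@]3(O[Si](CC)(CC)CC)C(=CC(=O)C3(C)C)[C@H](C)[C@H]1C2 | intermediate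
24 | (1S,2R,3S,4R,6R,7R)-C3 alcohol | Cc1oc(=O)c2c(c1C)O[C@@]1(O[Si](CC)(CC)CC)[C@H](O[Si](CC)(CC)CC)[C@H](O)[C@@]3(O[Si](CC)(CC)CC)C(=CC(=O)C3(C)C)[C@H](C)[C@H]1C2 | intermediate
25 | (1S,2R,4R,6R,7R)-C3 ketone, tris(triethylsilyl) derivative | Cc1oc(=O)c2c(c1C)O[C@@]1(O[Si](CC)(CC)CC)[C@H](O[Si](CC)(CC)CC)C(=O)[C@@]3(O[Si](CC)(CC)CC)C(=CC(=O)C3(C)C)[C@H](C)[C@H]1C2 | intermediate
26 | CNP0525404.1 | Cc1oc(=O)c2c(c1C)O[C@]1(O)[C@H](O)C(=O)[C@@]3(O)C(=CC(=O)C3(C)C)[C@H](C)[C@H]1C2 | target

## Step count and least certain steps

Total step count: 19. Longest linear sequence: 18 steps (steps 1–14 and 16–19).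

**Step 10 (key step).** Reversible homolysis of the doubly allylic C2–C4 bond could compete at the temperature needed, causing one-centre epimerisation to the unreactive trans isomer or a vinylcyclopropane-to-cyclopentene shift; adventitious acid could also strip an enol silane and open the alkoxycyclopropane. The fallback uses the charge-accelerated variant. Diketone 11 is treated with KN(SiMe3)2 at −78 °C to give the dipotassium bis(enolate) F1, which should rearrange below room temperature to the ring-expanded dipotassium bis(enolate) F2; quenching with Et3SiCl returns the route to 13.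

**Step 8.** Ionisation at C5 during the chromate rearrangement could trigger an alkoxy-assisted fragmentation of the adjacent cyclopropane. The fallback moves the oxygen without a cationic intermediate. Carbinol 10 is acetylated (Ac2O, DMAP) to the tertiary acetate F3; PdCl2(MeCN)2 (divalent palladium) induces a suprafacial [3,3] shift to the C9 acetate F4; catalytic K2CO3 in methanol gives allylic alcohol F5, and Dess–Martin oxidation rejoins the route at 11.

**Step 4.** The carbenoid could add to the ring alkene, which is also allylic to the ester oxygen, instead of the enol ether. The fallback makes the cyclopropanation intermolecular, where the ring alkene is too hindered to compete. Ketone 3 is reduced with the (S)-oxazaborolidine to the (R)-carbinol F6 and silylated (tBuMe2SiCl, imidazole) to F7. Diazoacetone with Rh2(OAc)4 should add to the enol ether anti to the silyloxy group, with the acetyl group trans to the ether, giving F8. Bu4NF gives F9, the C5 epimer of 8, and Dess–Martin oxidation rejoins the route at 9.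

**Step 16.** Self-condensation of the methide, or desilylation of the hindered enol silane by the liberated amine, could outrun the cycloaddition. The fallback forms the C7–C11 bond by enolate addition. Ketone 18 is converted with LiN(iPr)2 into the C7 lithium enolate F10. Mannich base 21 is methylated (MeI) to the ammonium iodide F11, which with LiN(SiMe3)2 releases methide 22 at low temperature in the presence of F10; the Michael adduct closes to the hemiketal F12 on work-up. DDQ then gives C3 alcohol F13, Dess–Martin oxidation gives ketone F14, and HF·pyridine rejoins the route at 26.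

**Step 2.** Both carbonyl substituents are sp2 carbons, so face discrimination could be poor, and the electron-rich carbonyl could react sluggishly. The fallback is a resolution. Ketone 3 is reduced with NaBH4–CeCl3 to the racemic carbinol F15; Burkholderia cepacia lipase with vinyl acetate should acylate the (R)-enantiomer to acetate F16 and leave the (S)-carbinol, which is 4.

Further compounds

F1 | step 10 | dipotassium bis(enolate) of 11 | [K+].[K+].C=C([O-])[C@H]1[C@H](OCc2ccc(OC)cc2)[C@@]13/C(=C/C)C=C([O-])C3(C)C
F2 | step 10 | ring-expanded dipotassium bis(enolate) (3S,6R) | [K+].[K+].[O-]C1=C[C@H](OCc3ccc(OC)cc3)C2=C(C=C([O-])C2(C)C)[C@H](C)C1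
F3 | step 8 | C5 tertiary acetate of 10 | CC(=O)[C@H]1[C@H](OCc2ccc(OC)cc2)[C@@]13[C@](OC(C)=O)(CC)C=CC3(C)C
F4 | step 8 | transposed C9 acetate with C5=C8 | CC(=O)[C@H]1[C@H](OCc2ccc(OC)cc2)[C@@]13C(CC)=C[C@@H](OC(C)=O)C3(C)C
F5 | step 8 | C9 allylic alcohol with C5=C8 | CC(=O)[C@H]1[C@H](OCc2ccc(OC)cc2)[C@@]13C(CC)=C[C@@H](O)C3(C)C
F6 | step 4 | (1R,5E)-5-{[(4-methoxybenzyl)oxy]methylidene}-4,4-dimethylcyclopent-2-en-1-ol | O[C@@H]1C=CC(C)(C)/C1=C\OCc1ccc(OC)cc1
F7 | step 4 | tert-butyldimethylsilyl ether of F6 | CC(C)(C)[Si](C)(C)O[C@@H]1C=CC(C)(C)/C1=C\OCc1ccc(OC)cc1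
F8 | step 4 | cyclopropyl methyl ketone with C5 silyloxy group anti to C2 | CC(=O)[C@H]1[C@H](OCc2ccc(OC)cc2)[C@@]13[C@H](O[Si](C)(C)C(C)(C)C)C=CC3(C)C
F9 | step 4 | C5 epimer of 8 | CC(=O)[C@H]1[C@H](OCc2ccc(OC)cc2)[C@@]13[C@H](O)C=CC3(C)C
F10 | step 16 | C7 lithium enolate of 18 | [Li+].[O-]C1=C[C@@H](C)C2=CC(=O)C(C)(C)[C@@]2(O[Si](CC)(CC)CC)[C@@H](OCc3ccc(OC)cc3)[C@H]1O[Si](CC)(CC)CC
F11 | step 16 | (4-hydroxy-5,6-dimethyl-2-oxo-2H-pyran-3-yl)methyl-trimethylammonium iodide | [I-].Cc1oc(=O)c(C[N+](C)(C)C)c(O)c1C
F12 | step 16 | trans-fused hemiketal with C2 and C4 silyl ethers and C3 4-methoxybenzyl ether | Cc1oc(=O)c2c(c1C)O[C@]1(O)[C@H](O[Si](CC)(CC)CC)[C@H](OCc4ccc(OC)cc4)[C@@]3(O[Si](CC)(CC)CC)C(=CC(=O)C3(C)C)[C@H](C)[C@H]1C2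
F13 | step 16 | C3 alcohol of F12 | Cc1oc(=O)c2c(c1C)O[C@]1(O)[C@H](O[Si](CC)(CC)CC)[C@H](O)[C@@]3(O[Si](CC)(CC)CC)C(=CC(=O)C3(C)C)[C@H](C)[C@H]1C2
F14 | step 16 | C3 ketone, 2,4-bis(triethylsilyl) ether of 26 | Cc1oc(=O)c2c(c1C)O[C@]1(O)[C@H](O[Si](CC)(CC)CC)C(=O)[C@@]3(O[Si](CC)(CC)CC)C(=CC(=O)C3(C)C)[C@H](C)[C@H]1C2
F15 | step 2 | racemic (5E)-5-{[(4-methoxybenzyl)oxy]methylidene}-4,4-dimethylcyclopent-2-en-1-ol | OC1C=CC(C)(C)/C1=C\OCc1ccc(OC)cc1
F16 | step 2 | (1R,5E)-5-{[(4-methoxybenzyl)oxy]methylidene}-4,4-dimethylcyclopent-2-en-1-yl acetate | CC(=O)O[C@@H]1C=CC(C)(C)/C1=C\OCc1ccc(OC)cc1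
A1 | alternative 1 | vinylene carbonate | O=C1OC=CO1
A2 | alternative 1 | oxygen-bridged C1 methyl ketal with C2/C3 carbonate | O1[C@@]2(OC)[C@H]3OC(=O)O[C@H]3[C@]1(C(C)(C)C(C)=O)C(=O)[C@H](C)[C@H]2COC(=O)C(C)(C)C
A3 | alternative 2 | 2-[(2-isopropyl-1,3-dioxolan-2-yl)methyl]-4-methoxypyrylium-3-olate | COc1cc[o+]c(CC2(OCCO2)C(C)C)c1[O-]
A4 | alternative 2 | 4-benzyl-3-[(E)-but-2-enoyl]oxazolidin-2-one (one enantiomer; configuration of the auxiliary not encoded in the SMILES of A4 or A5) | C/C=C/C(=O)N1C(Cc2ccccc2)COC1=O
A5 | alternative 2 | 8-oxabicyclo[3.2.1]octenone adduct with C6 methyl and C7 acyl trans | O1[C@@H]2C=C(OC)C(=O)[C@@]1(CC3(OCCO3)C(C)C)[C@H](C)[C@H]2C(=O)N4C(Cc5ccccc5)COC4=O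
A6 | alternative 3 | 2-(pentafluorophenyl)-6,7-dihydro-5H-pyrrolo[2,1-c][1,2,4]triazolium tetrafluoroborate | Fc1c(F)c(F)c(c(F)c1F)-[n+]1cn2CCCc2n1.F[B-](F)(F)F
A7 | alternative 3 | bicyclic α-ketol with saturated ring D | COC1(OC)[C@H](O[Si](C)(C)C(C)(C)C)C(=O)[C@@]2(O)[C@H](CC(=O)C2(C)C)[C@H](C)C1
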